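**Plan**
- Numbering used: ring A is the phenol ring and carries C7H2; C8 (CH), C8' (CHMe) and C7' (ArCH–O, on ring B) follow; C9 is the OCH2 carbon.
- Retrosynthesis: both bonds at the bridgehead C7' (C7'–O and C7'–C8') are cut together, then the biaryl bond, then O–C9 of the remaining oxetane, then C7–C8.
- Enabling feature: in the ring O–C9–C8–C8'–C7', C7' is the one atom bonded to the ring oxygen, to ring B and to C8'. Removing it leaves an oxetane (O, C9, C8, C8') on the ring A benzylic carbon and a ring B benzylic carbene, held face to face by the biaryl bond.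
- Forward: ring A benzyl bromide plus ethyl (R)-3-hydroxybutanoate gives the anti diol, then the trans oxetane; Suzuki coupling adds ring B as its aldehyde; the tosylhydrazone follows. In the key step the carbenoid at C7' is taken up by the oxetane oxygen and a [1,2]-shift of C8' enlarges the oxetane to the tetrahydrofuran while closing the eight-membered ring in the same bond.
- Stereochemistry: C8' comes from the chiral pool; C8 from the anti alkylation; C8' migrates with retention; C7' is fixed by the bridge (cis to C8).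
- The phenol is carried as its tosylate throughout, because this oxygen sits next to the carbenoid and must neither bind it nor hand over a group.

Key step: step 12

Remark on the chemistry (assumption): the SMILES fixes C7', C8 and C8' and has no descriptor for the biaryl axis, so the axis is not assigned here. Biaryls 13 and 14 are tetra-ortho-substituted and are taken as pairs of atropisomers that do not interconvert. Each can only close to the form of 17 with the same axis sense, and the two forms of 17 (same three centres) should be separable by chromatography.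

**Route**

Step 1
Reactants: 1 3-hydroxy-4,5-dimethoxybenzaldehyde
Product: 2 2-bromo-3-hydroxy-4,5-dimethoxybenzaldehyde
Conditions: Br2, NaOAc, AcOH, rt
Reagents that add atoms: bromine, BrBr
Why: Electrophilic aromatic bromination should go to C2, the only open position ortho to the free phenol and also para to the 5-methoxy group, as in the 2-bromination of isovanillin.

Step 2
Reactants: 2 2-bromo-3-hydroxy-4,5-dimethoxybenzaldehyde
Product: 3 2-bromo-3-formyl-5,6-dimethoxyphenyl 4-methylbenzenesulfonate
Conditions: TsCl, Et3N, DMAP (cat.), CH2Cl2, 0 °C to rt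
Reagents that add atoms: 4-methylbenzenesulfonyl chloride, Cc1ccc(cc1)S(=O)(=O)Cl
Why: Sulfonylation of the phenol gives an aryl sulfonate whose oxygen is a poor donor toward the later carbenoid, carries no group able to migrate, and should survive every step up to the last.

Step 3
Reactants: 3 2-bromo-3-formyl-5,6-dimethoxyphenyl 4-methylbenzenesulfonate
Product: 4 2-bromo-3-(hydroxymethyl)-5,6-dimethoxyphenyl 4-methylbenzenesulfonate
Conditions: NaBH4, MeOH/THF, 0 °C
Reagents that add atoms: none
Why: Borohydride reduction of the aldehyde is chemoselective in the presence of aryl bromide and aryl sulfonate.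

Step 4
Reactants: 4 2-bromo-3-(hydroxymethyl)-5,6-dimethoxyphenyl 4-methylbenzenesulfonate
Product: 5 2-bromo-3-(bromomethyl)-5,6-dimethoxyphenyl 4-methylbenzenesulfonate
Conditions: PBr3, CH2Cl2, 0 °C
Reagents that add atoms: phosphorus tribromide, BrP(Br)Br
Why: Bromination of a benzylic alcohol by PBr3 (SN2 displacement on the phosphite ester) is routine and leaves the other groups untouched.

Step 5
Reactants: 5 2-bromo-3-(bromomethyl)-5,6-dimethoxyphenyl 4-methylbenzenesulfonate; 6 ethyl (R)-3-hydroxybutanoate
Product: 7 ethyl (2R,3R)-2-{[2-bromo-4,5-dimethoxy-3-(tosyloxy)phenyl]methyl}-3-hydroxybutanoate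
Conditions: 6, LiN(i-Pr)2 (2.1 equiv to 6), THF, −78 to −20 °C; then 5, DMPU, −78 to 0 °C
Reagents that add atoms: none
Why: Fráter–Seebach alkylation: the chelated lithium alkoxide–enolate dianion of 6 is benzylated on the face away from the C3 methyl group, which sets the new centre (the future C8) anti to the carbinol carbon (the future C8', R from the chiral pool).

Step 6
Reactants: 7 ethyl (2R,3R)-2-{[2-bromo-4,5-dimethoxy-3-(tosyloxy)phenyl]methyl}-3-hydroxybutanoate
Product: 8 (2S,3R)-2-{[2-bromo-4,5-dimethoxy-3-(tosyloxy)phenyl]methyl}butane-1,3-diol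
Conditions: LiBH4, THF, 0 °C to rt
Reagents that add atoms: none
Why: Ester reduction by LiBH4 tolerates aryl bromide and aryl sulfonate and touches neither stereocentre (the descriptor at C2 changes only by priority).

Step 7
Reactants: 8 (2S,3R)-2-{[2-bromo-4,5-dimethoxy-3-(tosyloxy)phenyl]methyl}butane-1,3-diol
Product: 9 (2S,3R)-2-{[2-bromo-4,5-dimethoxy-3-(tosyloxy)phenyl]methyl}-3-hydroxybutyl 4-methylbenzenesulfonate
Conditions: TsCl (1.05 equiv), pyridine, CH2Cl2, 0 °C
Reagents that add atoms: 4-methylbenzenesulfonyl chloride, Cc1ccc(cc1)S(=O)(=O)Cl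
Why: Sulfonylation should select the primary over the secondary hydroxyl on steric grounds.

Step 8
Reactants: 9 (2S,3R)-2-{[2-bromo-4,5-dimethoxy-3-(tosyloxy)phenyl]methyl}-3-hydroxybutyl 4-methylbenzenesulfonate
Product: 10 2-bromo-5,6-dimethoxy-3-{[(2R,3S)-2-methyloxetan-3-yl]methyl}phenyl 4-methylbenzenesulfonate
Conditions: NaH, THF, 0 to 45 °C
Reagents that add atoms: none
Why: Intramolecular Williamson etherification (4-exo-tet) of the secondary alkoxide on the primary sulfonate closes the oxetane without touching either stereocentre, so the anti diol gives the trans-2,3-disubstituted oxetane.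

Step 9
Reactants: 10 2-bromo-5,6-dimethoxy-3-{[(2R,3S)-2-methyloxetan-3-yl]methyl}phenyl 4-methylbenzenesulfonate
Product: 11 5,6-dimethoxy-3-{[(2R,3S)-2-methyloxetan-3-yl]methyl}-2-(4,4,5,5-tetramethyl-1,3,2-dioxaborolan-2-yl)phenyl 4-methylbenzenesulfonate
Conditions: B2pin2, Pd(OAc)2 (cat.), SPhos, KOAc, 1,4-dioxane, 90 °C
Reagents that add atoms: bis(pinacolato)diboron, CC1(C)OB(OC1(C)C)B1OC(C)(C)C(C)(C)O1
Why: Miyaura borylation with a dialkylbiarylphosphine ligand is suited to di-ortho-substituted aryl bromides, and the aryl sulfonate and oxetane are inert under these weakly basic conditions.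

Step 10
Reactants: 11 5,6-dimethoxy-3-{[(2R,3S)-2-methyloxetan-3-yl]methyl}-2-(4,4,5,5-tetramethyl-1,3,2-dioxaborolan-2-yl)phenyl 4-methylbenzenesulfonate; 12 2-bromo-3,4,5-trimethoxybenzaldehyde
Product: 13 2'-formyl-3,4,4',5',6'-pentamethoxy-6-{[(2R,3S)-2-methyloxetan-3-yl]methyl}-[1,1'-biphenyl]-2-yl 4-methylbenzenesulfonate
Conditions: Pd(OAc)2 (cat.), SPhos, K3PO4, toluene/H2O, 100 °C
Reagents that add atoms: none
Why: Suzuki–Miyaura coupling with a dialkylbiarylphosphine ligand is the established way to tetra-ortho-substituted biaryls, the formyl-activated bromide 12 should add readily to palladium, no stereocentre is touched and the axis forms without control (see remark).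

Step 11
Reactants: 13 2'-formyl-3,4,4',5',6'-pentamethoxy-6-{[(2R,3S)-2-methyloxetan-3-yl]methyl}-[1,1'-biphenyl]-2-yl 4-methylbenzenesulfonate
Product: 14 (E)-N-tosylhydrazone of 13
Conditions: TsNHNH2, MeOH, 40 °C
Reagents that add atoms: 4-methylbenzenesulfonohydrazide, Cc1ccc(cc1)S(=O)(=O)NN
Why: Condensation of the aldehyde with the sulfonohydrazide needs no acid, so the oxetane should be safe.

Step 12
Reactants: 14 (E)-N-tosylhydrazone of 13
Product: 17 O-tosyl derivative of the target (bridged tetrahydrofuran), via aryldiazomethane 15 (not isolated), via bicyclic oxonium ylide 16 (not isolated)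
Conditions: NaH, THF, 0 °C to rt; then slow addition to Cu(hfacac)2 (copper bis(hexafluoroacetylacetonate), 5 mol%), BnEt3NCl (10 mol%), toluene, 70 °C, high dilution
Reagents that add atoms: none
Why: Proposed new method: the sodium salt of 14 loses sulfinate (Bamford–Stevens) to give aryldiazomethane 15, whose copper carbenoid at C7' is attacked by the oxetane oxygen (the most Lewis-basic site, held three bonds beyond the ring A benzylic carbon directly across the biaryl cleft) to give oxonium ylide 16, and a Stevens [1,2]-shift then moves C8' from the oxonium oxygen to the carbanionic C7'. The closest known reaction type is the copper- or rhodium-catalysed one-carbon ring expansion of oxetanes to tetrahydrofurans by diazo compounds, known between two molecules, together with intramolecular oxonium ylide/[1,2]-shift routes to bridged ethers; new here are the donor aryl carbenoid tethered through a biaryl and the medium ring formed in the shift. Ring closures: the nine-membered ylide ring forms by oxygen-to-carbenoid attack, the tetrahydrofuran arises by four-to-five ring expansion of the oxetane, and the eight-membered carbocycle closes in the same C7'–C8' bond formation, as a ring contraction of the ylide ring. Stereocontrol: C8' should migrate with retention within the short-lived radical pair (the methyl/arylmethyl trans arrangement of 10 is kept, and is also the more stable one should the radical relax), and C7' is a bridgehead that can only take the configuration in which the biaryl spans C7' and C8 cis. Selectivity needed: ylide formation must beat 1,6 C–H insertion into the ring A benzylic CH2 and attack on the ring A oxygen, and C8' must migrate in preference to C9; copper (which favours ylide formation over insertion), the non-nucleophilic and non-migrating sulfonate, and the secondary versus primary nature of C8' versus C9 are relied on for this.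

Step 13
Reactants: 17 O-tosyl derivative of the target (bridged tetrahydrofuran)
Product: 18 target, (7'R,8R,8'R)-7',9-epoxy dibenzocyclooctadiene lignan with the free phenol on ring A
Conditions: KOH, EtOH/H2O, 80 °C; then aq. NH4Cl
Reagents that add atoms: none
Why: Alkaline S–O cleavage of the aryl sulfonate frees the phenol, while the benzylic cyclic ether, the methyl ethers and the three stereocentres are inert to hydroxide.

**Compound list**

1 | 3-hydroxy-4,5-dimethoxybenzaldehyde | O=Cc1cc(O)c(OC)c(OC)c1 | starting material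
2 | 2-bromo-3-hydroxy-4,5-dimethoxybenzaldehyde | O=Cc1cc(OC)c(OC)c(O)c1Br | intermediate
3 | 2-bromo-3-formyl-5,6-dimethoxyphenyl 4-methylbenzenesulfonate | O=Cc1cc(OC)c(OC)c(OS(=O)(=O)c2ccc(C)cc2)c1Br | intermediate
4 | 2-bromo-3-(hydroxymethyl)-5,6-dimethoxyphenyl 4-methylbenzenesulfonate | OCc1cc(OC)c(OC)c(OS(=O)(=O)c2ccc(C)cc2)c1Br | intermediate
5 | 2-bromo-3-(bromomethyl)-5,6-dimethoxyphenyl 4-methylbenzenesulfonate | BrCc1cc(OC)c(OC)c(OS(=O)(=O)c2ccc(C)cc2)c1Br | intermediate
6 | ethyl (R)-3-hydroxybutanoate | CCOC(=O)C[C@@H](C)O | starting material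
7 | ethyl (2R,3R)-2-{[2-bromo-4,5-dimethoxy-3-(tosyloxy)phenyl]methyl}-3-hydroxybutanoate | CCOC(=O)[C@H](Cc1cc(OC)c(OC)c(OS(=O)(=O)c2ccc(C)cc2)c1Br)[C@@H](C)O | intermediate
8 | (2S,3R)-2-{[2-bromo-4,5-dimethoxy-3-(tosyloxy)phenyl]methyl}butane-1,3-diol | OC[C@H](Cc1cc(OC)c(OC)c(OS(=O)(=O)c2ccc(C)cc2)c1Br)[C@@H](C)O | intermediate
9 | (2S,3R)-2-{[2-bromo-4,5-dimethoxy-3-(tosyloxy)phenyl]methyl}-3-hydroxybutyl 4-methylbenzenesulfonate | Cc1ccc(cc1)S(=O)(=O)OC[C@H](Cc1cc(OC)c(OC)c(OS(=O)(=O)c2ccc(C)cc2)c1Br)[C@@H](C)O | intermediate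
10 | 2-bromo-5,6-dimethoxy-3-{[(2R,3S)-2-methyloxetan-3-yl]methyl}phenyl 4-methylbenzenesulfonate | C[C@H]1OC[C@@H]1Cc1cc(OC)c(OC)c(OS(=O)(=O)c2ccc(C)cc2)c1Br | intermediate
11 | 5,6-dimethoxy-3-{[(2R,3S)-2-methyloxetan-3-yl]methyl}-2-(4,4,5,5-tetramethyl-1,3,2-dioxaborolan-2-yl)phenyl 4-methylbenzenesulfonate | C[C@H]1OC[C@@H]1Cc1cc(OC)c(OC)c(OS(=O)(=O)c2ccc(C)cc2)c1B1OC(C)(C)C(C)(C)O1 | intermediate
12 | 2-bromo-3,4,5-trimethoxybenzaldehyde | O=Cc1cc(OC)c(OC)c(OC)c1Br | starting material
13 | 2'-formyl-3,4,4',5',6'-pentamethoxy-6-{[(2R,3S)-2-methyloxetan-3-yl]methyl}-[1,1'-biphenyl]-2-yl 4-methylbenzenesulfonate | C[C@H]1OC[C@@H]1Cc1cc(OC)c(OC)c(OS(=O)(=O)c2ccc(C)cc2)c1-c1c(C=O)cc(OC)c(OC)c1OC | intermediate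
14 | (E)-N-tosylhydrazone of 13 | C[C@H]1OC[C@@H]1Cc1cc(OC)c(OC)c(OS(=O)(=O)c2ccc(C)cc2)c1-c1c(/C=N/NS(=O)(=O)c2ccc(C)cc2)cc(OC)c(OC)c1OC | intermediate
15 | aryldiazomethane, 2'-(diazomethyl) analogue of 13 | C[C@H]1OC[C@@H]1Cc1cc(OC)c(OC)c(OS(=O)(=O)c2ccc(C)cc2)c1-c1c(C=[N+]=[N-])cc(OC)c(OC)c1OC | intermediate
16 | bicyclic oxonium ylide (oxetane oxygen bonded to C7', carbanion at C7') | C[C@H]1[O+]2C[C@@H]1Cc1cc(OC)c(OC)c(OS(=O)(=O)c3ccc(C)cc3)c1-c1c([CH-]2)cc(OC)c(OC)c1OC | intermediate
17 | O-tosyl derivative of the target (bridged tetrahydrofuran) | COc1cc2c(c(OS(=O)(=O)c3ccc(C)cc3)c1OC)-c1c(cc(OC)c(OC)c1OC)[C@@H]1OC[C@H](C2)[C@H]1C | intermediate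
18 | target, (7'R,8R,8'R)-7',9-epoxy dibenzocyclooctadiene lignan | COc1cc2c(c(O)c1OC)-c1c(cc(OC)c(OC)c1OC)[C@@H]1OC[C@H](C2)[C@H]1C | target

**Step count and risks**

Total step count: 13. Longest linear sequence: 13 steps (1 to 18); 6 and 12 enter as purchased fragments.

Steps most likely to fail:

1. Step 12 (proposed new method). The carbenoid may insert into the benzylic C–H bonds of ring A through a six-membered transition state, or dimerise, before the oxetane oxygen reaches it. The shift may take C9 instead of C8'. Each atropisomer of 14 can close only within its own axis sense. The fallback sets out from 11 and 12 and returns at 17; it builds the tetrahydrofuran between two molecules and forms the biaryl bond last. Aldehyde 12 is condensed with TsNHNH2 to the tosylhydrazone F1. Its sodium salt, added slowly in excess to oxetane 11 with Cu(hfacac)2 at 60–70 °C, gives (2-bromo-3,4,5-trimethoxyphenyl)diazomethane F2 in the flask. By the known two-component carbenoid ring expansion of an oxetane this should give the 2-aryl-3-methyl-4-(arylmethyl)tetrahydrofuran F3, with C8' retained and the aryl group expected trans to the methyl group. F3 carries the bromide on ring B and the boronate on ring A. An intramolecular Suzuki–Miyaura coupling (Pd(OAc)2, SPhos, K3PO4, toluene/H2O, high dilution) should close the eight-membered ring to 17, with the axis set under control of the rigid tetrahydrofuran.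

2. Step 10. Transmetalation at the tetra-ortho-substituted junction may be slow enough for protodeboronation of 11 to take over, and the axis forms without control. The fallback sets out from 10 and returns at 13; it makes the biaryl bond within a temporary lactone ring. The tosylate of 10 is cleaved (KOH, EtOH/H2O) to the phenol F4, which is acylated with 3,4,5-trimethoxybenzoyl chloride (Et3N, DMAP) to the aryl benzoate F5. Intramolecular direct arylation (Pd(OAc)2, PPh3, K2CO3, DMA, 130 °C) joins the ring A bromide carbon to an ortho carbon of the benzoate and gives the benzo[c]chromen-6-one F6. Reduction of the lactone (LiAlH4, THF, 0 °C, or borane with either antipode of the Corey–Bakshi–Shibata catalyst where one atropisomer is wanted) gives the hydroxymethyl biaryl phenol F7. The phenol is tosylated selectively (TsCl, K2CO3, acetone) to the benzylic alcohol F8, and MnO2 in CH2Cl2 oxidises it to 13.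

3. Step 5. The dianion may attack the aryl sulfonate at sulfur, or be alkylated at oxygen or twice at carbon, and proton exchange may erode the anti selectivity. The fallback sets out from 5 and returns at 8; it uses a cyclic acetal enolate with no free alkoxide. Commercial (2R,6R)-2-tert-butyl-6-methyl-1,3-dioxan-4-one (from (R)-3-hydroxybutanoic acid and pivalaldehyde) is deprotonated with LiN(i-Pr)2 in THF at −78 °C and benzylated with 5 trans to the 6-methyl group, to give the 5-alkylated dioxanone F9. LiBH4 in THF then reduces the acylal to diol 8.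

**Further compounds**

F1 | step 12 | N'-[(E)-(2-bromo-3,4,5-trimethoxyphenyl)methylidene]-4-methylbenzenesulfonohydrazide | Cc1ccc(cc1)S(=O)(=O)N/N=C/c1cc(OC)c(OC)c(OC)c1Br
F2 | step 12 | (2-bromo-3,4,5-trimethoxyphenyl)diazomethane | [N-]=[N+]=Cc1cc(OC)c(OC)c(OC)c1Br
F3 | step 12 | 3-{[(3R,4R,5R)-5-(2-bromo-3,4,5-trimethoxyphenyl)-4-methyloxolan-3-yl]methyl}-5,6-dimethoxy-2-(4,4,5,5-tetramethyl-1,3,2-dioxaborolan-2-yl)phenyl 4-methylbenzenesulfonate | COc1cc([C@@H]2OC[C@H](Cc3cc(OC)c(OC)c(OS(=O)(=O)c4ccc(C)cc4)c3B3OC(C)(C)C(C)(C)O3)[C@H]2C)c(Br)c(OC)c1OC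
F4 | step 10 | 2-bromo-5,6-dimethoxy-3-{[(2R,3S)-2-methyloxetan-3-yl]methyl}phenol | C[C@H]1OC[C@@H]1Cc1cc(OC)c(OC)c(O)c1Br
F5 | step 10 | 2-bromo-5,6-dimethoxy-3-{[(2R,3S)-2-methyloxetan-3-yl]methyl}phenyl 3,4,5-trimethoxybenzoate | C[C@H]1OC[C@@H]1Cc1cc(OC)c(OC)c(OC(=O)c2cc(OC)c(OC)c(OC)c2)c1Br
F6 | step 10 | 3,4,8,9,10-pentamethoxy-1-{[(2R,3S)-2-methyloxetan-3-yl]methyl}-6H-benzo[c]chromen-6-one | C[C@H]1OC[C@@H]1Cc1cc(OC)c(OC)c2OC(=O)c3cc(OC)c(OC)c(OC)c3-c12
F7 | step 10 | 2'-(hydroxymethyl)-3,4,4',5',6'-pentamethoxy-6-{[(2R,3S)-2-methyloxetan-3-yl]methyl}-[1,1'-biphenyl]-2-ol | C[C@H]1OC[C@@H]1Cc1cc(OC)c(OC)c(O)c1-c1c(CO)cc(OC)c(OC)c1OC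
F8 | step 10 | 2'-(hydroxymethyl)-3,4,4',5',6'-pentamethoxy-6-{[(2R,3S)-2-methyloxetan-3-yl]methyl}-[1,1'-biphenyl]-2-yl 4-methylbenzenesulfonate | C[C@H]1OC[C@@H]1Cc1cc(OC)c(OC)c(OS(=O)(=O)c2ccc(C)cc2)c1-c1c(CO)cc(OC)c(OC)c1OC
F9 | step 5 | 2-bromo-3-{[(2R,4R,5R)-2-tert-butyl-4-methyl-6-oxo-1,3-dioxan-5-yl]methyl}-5,6-dimethoxyphenyl 4-methylbenzenesulfonate | CC(C)(C)[C@H]1OC(=O)[C@H](Cc2cc(OC)c(OC)c(OS(=O)(=O)c3ccc(C)cc3)c2Br)[C@@H](C)O1
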